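**Retrosynthetic overview**
- Euchrenone b1 is 6,8,3'-triprenylgenistein. Each C-prenyl group sits ortho to one phenolic oxygen (C6 next to O5, C8 next to O7, C3' next to O4').
- Three retro-[3,3] (aromatic Claisen) shifts turn the three ArCH2CH=CMe2 groups into three aryl 1,1-dimethylallyl ethers, giving the tris-ether of genistein.
- Key disconnection: the three ArO–CMe2CH=CH2 carbon–oxygen bonds. All three are made in one palladium-catalysed operation from genistein and a tertiary allylic carbonate, itself made from 2-methylbut-3-en-2-ol and Boc2O.
- No ring is built. Rings A, C and B are bought intact in genistein.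

Assumption: the target has no stereocentre and no stereogenic double bond, so it is achiral and needs no stereocontrol. The SMILES is read as 5,7,4'-trihydroxy-6,8,3'-triprenylisoflavone.

**Step 1**
Reactants: 1 2-methylbut-3-en-2-ol
Product: 3 tert-butyl 2-methylbut-3-en-2-yl carbonate, via lithium 2-methylbut-3-en-2-olate 2 (not isolated)
Conditions: n-BuLi (1.05 equiv), THF, −78 °C, 30 min; Boc2O (1.1 equiv), −78 °C → rt, 3 h; H2O quench
Reagents that add atoms: di-tert-butyl dicarbonate (Boc2O), CC(C)(C)OC(=O)OC(=O)OC(C)(C)C; n-butyllithium, [Li]CCCC (supplies only the lithium of 2)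
Why: O-acylation of an alkoxide, in which the lithium alkoxide of the hindered tertiary allylic alcohol attacks Boc2O and expels tert-butyl carbonate, which breaks down to CO2 and tert-butoxide; no stereocentre is formed.

**Step 2**
Reactants: 4 genistein (5,7,4'-trihydroxyisoflavone); 3 tert-butyl 2-methylbut-3-en-2-yl carbonate (3.6 equiv)
Product: 6 5,7,4'-tris-O-(1,1-dimethylallyl)genistein, via genistein 7,4'-bis(1,1-dimethylallyl) ether 5 (not isolated)
Conditions: Pd2(dba)3·CHCl3 (4 mol %), dppb (10 mol %), THF, Ar, 0 °C, 2 h, then 15 °C, 4 h; cold filtration through Et3N-deactivated SiO2; used at once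
Reagents that add atoms: none
Why: Proposed new method: zerovalent palladium ionises 3 with loss of CO2 to a cationic η3-1,1-dimethylallyl complex plus tert-butoxide, a base strong enough to deprotonate even the hydrogen-bonded 5-OH of 5; because no alkali cation is present to re-chelate the 4-keto-5-oxide, and the chelating diphosphine stops it from binding to palladium as an O,O-chelate, the phenoxide sits as a tight ion pair on the allyl cation and attacks the more substituted, more cationic terminus, while low temperature and prompt removal of palladium keep the kinetic tertiary ethers from re-ionising to linear prenyl ethers; the closest known reaction type is the Tsuji–Trost decarboxylative O-reverse-prenylation of free, non-chelated phenols with tertiary allylic carbonates, which normally leaves peri-carbonyl-chelated hydroxyls untouched and has not been shown threefold on an isoflavone; no stereocentre is formed.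

**Step 3**
Reactants: 6 5,7,4'-tris-O-(1,1-dimethylallyl)genistein
Product: 9 euchrenone b1 (5,7,4'-trihydroxy-6,8,3'-triprenylisoflavone), via 6-prenyl-7,4'-bis-ether 7 (not isolated), via 6,8-diprenyl-4'-mono-ether 8 (not isolated)
Conditions: PhNEt2 (degassed, 0.05 M), BHT (5 mol %), Ar, 70 °C, 2 h, then 150 °C, 6 h
Reagents that add atoms: none
Why: Threefold aromatic Claisen rearrangement, in which each [3,3] shift inverts the allyl unit and trades a tertiary O–CMe2 bond for an ArCH2CH=CMe2 group; O5 can reach only C6 (C4a is quaternary) and should move first, since it is the most strained ether and gains the 5-OH···O=C4 hydrogen bond, so C8 is then the only free ortho site for O7 and C3' (equivalent to C5') the site for O4'; the basic solvent speeds rearomatisation and suppresses acid-induced chroman formation, and no stereocentre is formed.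

**Compound list**
1 | 2-methylbut-3-en-2-ol | C=CC(C)(C)O | starting material
2 | lithium 2-methylbut-3-en-2-olate | [Li+].[O-]C(C)(C)C=C | intermediate (not isolated)
3 | tert-butyl 2-methylbut-3-en-2-yl carbonate | C=CC(C)(C)OC(=O)OC(C)(C)C | intermediate
4 | genistein (5,7-dihydroxy-3-(4-hydroxyphenyl)-4H-chromen-4-one) | O=c1c(-c2ccc(O)cc2)coc2cc(O)cc(O)c12 | starting material
5 | genistein 7,4'-bis(1,1-dimethylallyl) ether (5-hydroxy-7,4'-bis[(2-methylbut-3-en-2-yl)oxy]isoflavone) | O=c1c(-c2ccc(OC(C)(C)C=C)cc2)coc2cc(OC(C)(C)C=C)cc(O)c12 | intermediate (not isolated)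
6 | 5,7,4'-tris-O-(1,1-dimethylallyl)genistein (5,7,4'-tris[(2-methylbut-3-en-2-yl)oxy]isoflavone) | O=c1c(-c2ccc(OC(C)(C)C=C)cc2)coc2cc(OC(C)(C)C=C)cc(OC(C)(C)C=C)c12 | intermediate
7 | 6-prenyl-7,4'-bis-ether (5-hydroxy-6-(3-methylbut-2-enyl)-7,4'-bis[(2-methylbut-3-en-2-yl)oxy]isoflavone) | O=c1c(-c2ccc(OC(C)(C)C=C)cc2)coc2cc(OC(C)(C)C=C)c(CC=C(C)C)c(O)c12 | intermediate (not isolated)
8 | 6,8-diprenyl-4'-mono-ether (5,7-dihydroxy-6,8-bis(3-methylbut-2-enyl)-4'-[(2-methylbut-3-en-2-yl)oxy]isoflavone) | O=c1c(-c2ccc(OC(C)(C)C=C)cc2)coc2c(CC=C(C)C)c(O)c(CC=C(C)C)c(O)c12 | intermediate (not isolated)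
9 | euchrenone b1 (5,7,4'-trihydroxy-6,8,3'-tris(3-methylbut-2-enyl)isoflavone; achiral) | CC(C)=CCc1cc(-c2coc3c(CC=C(C)C)c(O)c(CC=C(C)C)c(O)c3c2=O)ccc1O | target

**Step count**
Total step count: 3.
Longest linear sequence: 3 (1 → 3 → 6 → 9), with two steps from genistein.

**Steps most likely to fail**

*First, step 2 (the new step).*
- Risk: the chelated, hindered 5-oxide may not attack the tertiary terminus.
- Risk: it may give the linear 5-O-prenyl ether instead.
- Risk: the 5-ether may re-ionise or rearrange early and then be alkylated again.
- The fallback uses only known chemistry. It sets out from 4 (with 3) and comes back at 9.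
- With Pd(PPh3)4 and only 2.2 equiv of 3 in THF at 0 °C, the reaction stops at the bis-ether 5, which is now isolated.
- Heating 5 in PhNEt2 at 150 °C gives, by twofold Claisen rearrangement, a mixture of 8,3'-diprenylgenistein F1 and 6,3'-diprenylgenistein F2.
- The mixture need not be separated, because each isomer has only one free ring A carbon left.
- Base-mediated nuclear C-prenylation of both (prenyl bromide, KOH, MeOH, 0 °C) converges on 9. The yield is modest, since O-alkylation competes.

*Second, step 3.*
- Risk: loss of isoprene from the tertiary ethers.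
- Risk: a premature O7 → C6 shift, which would block the O5 shift.
- Risk: chroman formation at 150 °C.
- The fallback sets out from 4 and comes back at 9. It builds the prenyl groups by olefin metathesis on robust allyl groups.
- Exhaustive O-allylation (allyl bromide, K2CO3, DMF, 70 °C) gives 5,7,4'-tri-O-allylgenistein F3.
- Triple Claisen rearrangement (PhNEt2, 210 °C) gives 6,8,3'-triallylgenistein F4.
- Threefold cross-metathesis with excess 2-methylbut-2-ene gives 9. The catalyst is the second-generation Grubbs catalyst, RuCl2(=CHPh)(PCy3)(SIMes), in CH2Cl2 at 40 °C.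

*Third, step 1.*
- Risk: sluggish or incomplete acylation of the tertiary alcohol, and loss of the volatile, ionisation-prone carbonate on purification.
- The fallback sets out from 4 and comes back at 6. It reaches the same η3-1,1-dimethylallyl palladium cation from the primary isomer.
- Commercial prenol (3-methylbut-2-en-1-ol) is treated with Boc2O and catalytic DMAP in CH2Cl2. This gives tert-butyl 3-methylbut-2-enyl carbonate F5, an easily made and stable primary carbonate.
- F5 replaces 3 under the conditions of step 2 and delivers 6 through the common allyl complex.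

**Further compounds**
F1 | step 2 | 8,3'-diprenylgenistein (isolupalbigenin) | CC(C)=CCc1cc(-c2coc3c(CC=C(C)C)c(O)cc(O)c3c2=O)ccc1O
F2 | step 2 | 6,3'-diprenylgenistein (lupalbigenin) | CC(C)=CCc1cc(-c2coc3cc(O)c(CC=C(C)C)c(O)c3c2=O)ccc1O
F3 | step 3 | 5,7,4'-tri-O-allylgenistein | C=CCOc1ccc(-c2coc3cc(OCC=C)cc(OCC=C)c3c2=O)cc1
F4 | step 3 | 6,8,3'-triallylgenistein | C=CCc1cc(-c2coc3c(CC=C)c(O)c(CC=C)c(O)c3c2=O)ccc1O
F5 | step 1 | tert-butyl 3-methylbut-2-enyl carbonate | CC(C)=CCOC(=O)OC(C)(C)C
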